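**Retrosynthetic overview**
1. Target 24 ⇐ selective acetylation of 23 ⇐ sp2–sp3 Negishi coupling of (Z)-α-iodo enoate 20 ⇐ hydroxyl-directed trans-hydroalumination/iodination of ynoate 18 ⇐ catalytic asymmetric propiolate addition to aldehyde 16.
2. 16 ⇐ thioester reduction and copper-catalysed asymmetric conjugate methylation of enethioate 14 ⇐ Wittig reaction of aldehyde 13 ⇐ oxidation and auxiliary removal from cyclohexenol imide 11.
3. The only carbocycle (the cyclohexene) is made in one flask from acyclic imide 8 and but-3-en-2-one 9 by a [3+3] annulation: a Michael addition makes the ring CH2–CH bond, then Ni/Cr vinylation of the freed ketone makes the ring vinyl CH–C(OH)CH3 bond.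
4. Enabling feature: the ring carbinol carbon C(OH)CH3 with its two ring CH2 groups is but-3-en-2-one, and the other three ring carbons (CH–CH=CH) are a (Z)-4-iodobut-3-enoyl unit. Its exocyclic acyl carbon makes the ring CH an auxiliary-controlled enolate carbon, and its cis C–I bond is a latent vinyl anion that reductive polarity reversal joins to the equally electrophilic ketone carbon.
5. 8 ⇐ but-3-yn-1-ol by iodination, diimide cis-reduction, oxidation and N-acylation of the oxazolidinone (the oxazolidinone ring is bought, not built).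

Key step: step 5

Remark: the thioester ylide of step 8 is taken as a purchasable reagent, and the ligand antipodes named in steps 9 and 11 assume the usual sense of induction (the mirror-image ligand is to be used if that sense proves opposite).

**Step 1**
Reactants: 1 but-3-yn-1-ol
Product: 2 4-iodobut-3-yn-1-ol
Conditions: N-iodosuccinimide, AgNO3 (cat.), acetone, 23 °C, dark
Reagents that add atoms: N-iodosuccinimide, O=C1CCC(=O)N1I
Why: Silver-catalysed electrophilic iodination of the terminal alkyne (through the silver acetylide) should give the 1-iodoalkyne; no stereocentre is involved.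

**Step 2**
Reactants: 2 4-iodobut-3-yn-1-ol
Product: 3 (3Z)-4-iodobut-3-en-1-ol
Conditions: 2-O2NC6H4SO2NHNH2, Et3N, THF/i-PrOH, 23 °C
Reagents that add atoms: none
Why: Diimide reduction delivers both hydrogens to the same side of the triple bond and does not cleave C–I bonds, so the (Z)-vinyl iodide should result.

**Step 3**
Reactants: 3 (3Z)-4-iodobut-3-en-1-ol
Product: 5 (3Z)-4-iodobut-3-enoic acid, via iodo aldehyde 4 (not isolated)
Conditions: TEMPO (cat.), PhI(OAc)2, MeCN/H2O, 23 °C
Reagents that add atoms: water, O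
Why: Oxoammonium (TEMPO) oxidation to the aldehyde and, through its hydrate, to the acid runs near neutral pH, which should leave the vinyl iodide and the β,γ-position of the double bond untouched.

**Step 4**
Reactants: 5 (3Z)-4-iodobut-3-enoic acid; 6 (4S)-4-benzyl-1,3-oxazolidin-2-one
Product: 8 (4S)-4-benzyl-3-[(3Z)-4-iodobut-3-enoyl]-1,3-oxazolidin-2-one, via mixed pivalic anhydride 7 (not isolated)
Conditions: t-BuCOCl, Et3N, THF, −20 °C; then 6, LiCl, −20 → 0 °C
Reagents that add atoms: none
Why: N-Acylation of the oxazolidinone by the mixed anhydride (LiCl-assisted) is a standard way to make such imides, and the low temperature should prevent migration of the double bond into conjugation.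

**Step 5**
Reactants: 8 (4S)-4-benzyl-3-[(3Z)-4-iodobut-3-enoyl]-1,3-oxazolidin-2-one; 9 but-3-en-2-one
Product: 11 (4S)-4-benzyl-3-[(1S,4S)-4-hydroxy-4-methylcyclohex-2-ene-1-carbonyl]-1,3-oxazolidin-2-one, via keto imide 10 (not isolated)
Conditions: TiCl3(OiPr), iPr2NEt, CH2Cl2, 0 °C; 9, 0 °C; i-PrOH, 2,6-lutidine, evaporate; CrCl2, NiCl2 (cat.), DMF, 23 °C (one flask)
Reagents that add atoms: none
Why: Proposed new method: a one-flask [3+3] annulation that merges two reaction types known separately, the chlorotitanium-enolate Michael addition of N-acyl oxazolidinones to vinyl ketones and the intramolecular Nozaki–Hiyama–Kishi addition of a vinyl iodide to a ketone; the chelated (Z)-titanium dienolate of 8 attacks but-3-en-2-one through its α-carbon on the face away from the benzyl group (ring CH2–CH bond, the CH set as S by the auxiliary), alcoholysis frees methyl ketone 10, and nickel-catalysed insertion into the C–I bond with transmetalation to chromium gives a (Z)-vinylchromium species that adds to the ketone (vinyl CH–carbinol bond). The two carbons joined in the second event are both electrophilic (C–I carbon and C=O carbon), so this bond rests on reductive polarity reversal by divalent chromium. The six-membered ring closes in a 6-exo-trig mode onto the carbonyl group, and the cis geometry of the vinyl iodide is what allows it. The carbinol centre is set in the ring transition state, a half-chair with the acyl-bearing CH pseudo-equatorial and a four-centre C–Cr/C=O array that holds the carbonyl oxygen in the plane of the vinyl group, so methyl is pseudo-axial and OH ends trans to the acyl group (1S,4S). The step needs α- rather than γ-attack of the dienolate (titanium chelate, iodine on the γ-carbon), retention of the Z geometry (inherent to the Ni/Cr manifold) and attack on the ketone rather than the imide carbonyls (ring size, and the inertness of imides to organochromium reagents).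

**Step 6**
Reactants: 11 (4S)-4-benzyl-3-[(1S,4S)-4-hydroxy-4-methylcyclohex-2-ene-1-carbonyl]-1,3-oxazolidin-2-one
Product: 12 (1S,4S)-4-(hydroxymethyl)-1-methylcyclohex-2-en-1-ol
Conditions: LiBH4, MeOH, THF, 0 °C
Reagents that add atoms: none
Why: Hydride reduction of the exocyclic imide carbonyl releases the auxiliary and should give the primary alcohol without touching the adjacent stereocentre or the ring alkene.

**Step 7**
Reactants: 12 (1S,4S)-4-(hydroxymethyl)-1-methylcyclohex-2-en-1-ol
Product: 13 (1S,4S)-4-hydroxy-4-methylcyclohex-2-ene-1-carbaldehyde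
Conditions: Dess–Martin periodinane, pyridine, CH2Cl2, 0 °C; used crude at once
Reagents that add atoms: none
Why: Buffered Dess–Martin oxidation can only oxidise the primary alcohol (the tertiary one has no carbinol hydrogen), and immediate use of the β,γ-unsaturated aldehyde should avoid epimerisation or conjugation.

**Step 8**
Reactants: 13 (1S,4S)-4-hydroxy-4-methylcyclohex-2-ene-1-carbaldehyde
Product: 14 S-ethyl (2E)-3-[(1S,4S)-4-hydroxy-4-methylcyclohex-2-en-1-yl]prop-2-enethioate
Conditions: Ph3P=CHC(O)SEt, CH2Cl2, 23 °C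
Reagents that add atoms: S-ethyl 2-(triphenyl-λ5-phosphanylidene)ethanethioate, CCSC(=O)C=P(c1ccccc1)(c1ccccc1)c1ccccc1
Why: Wittig olefination with the stabilised, non-basic thioester ylide should give the (E)-enethioate without epimerising the allylic centre.

**Step 9**
Reactants: 14 S-ethyl (2E)-3-[(1S,4S)-4-hydroxy-4-methylcyclohex-2-en-1-yl]prop-2-enethioate
Product: 15 S-ethyl (3R)-3-[(1R,4S)-4-hydroxy-4-methylcyclohex-2-en-1-yl]butanethioate
Conditions: MeMgBr (excess, to cover the free OH), CuBr·SMe2 (cat.), (S,R)-Josiphos (cat.), t-BuOMe, −75 °C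
Reagents that add atoms: methylmagnesium bromide, C[Mg]Br
Why: Copper-catalysed asymmetric conjugate addition of the Grignard reagent to the α,β-unsaturated thioester should set the methyl-bearing centre as 3R under control of the ferrocenyl diphosphine–copper catalyst rather than the substrate.

**Step 10**
Reactants: 15 S-ethyl (3R)-3-[(1R,4S)-4-hydroxy-4-methylcyclohex-2-en-1-yl]butanethioate
Product: 16 (3R)-3-[(1R,4S)-4-hydroxy-4-methylcyclohex-2-en-1-yl]butanal
Conditions: i-Bu2AlH, CH2Cl2, −78 °C
Reagents that add atoms: none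
Why: Partial reduction of a thioester by the aluminium hydride stops at the hemithioacetal aluminate, which should give the aldehyde on work-up.

**Step 11**
Reactants: 16 (3R)-3-[(1R,4S)-4-hydroxy-4-methylcyclohex-2-en-1-yl]butanal; 17 methyl prop-2-ynoate
Product: 18 methyl (4R,6R)-4-hydroxy-6-[(1R,4S)-4-hydroxy-4-methylcyclohex-2-en-1-yl]hept-2-ynoate
Conditions: Me2Zn, (S,S)-ProPhenol (cat.), Ph3PO (cat.), toluene, 0 °C
Reagents that add atoms: none
Why: Catalytic asymmetric alkynylation, in which the dinuclear zinc–ProPhenol catalyst delivers the zinc propiolate to one face of the aldehyde, should set the 4R carbinol by catalyst control.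

**Step 12**
Reactants: 18 methyl (4R,6R)-4-hydroxy-6-[(1R,4S)-4-hydroxy-4-methylcyclohex-2-en-1-yl]hept-2-ynoate
Product: 20 methyl (2Z,4R,6R)-4-hydroxy-6-[(1R,4S)-4-hydroxy-4-methylcyclohex-2-en-1-yl]-2-iodohept-2-enoate, via cyclic alkenylalanate 19 (not isolated)
Conditions: NaAlH2(OCH2CH2OMe)2, THF, −72 °C; then I2, −72 → 0 °C
Reagents that add atoms: iodine, [I][I]
Why: Hydroxyl-directed trans-hydroalumination of the ynoate puts hydride on the β-carbon and aluminium on the α-carbon, held cis to the carbinol in a five-membered alkoxyalanate, and iodinolysis with retention should give the (Z)-α-iodo enoate.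

**Step 13**
Reactants: 20 methyl (2Z,4R,6R)-4-hydroxy-6-[(1R,4S)-4-hydroxy-4-methylcyclohex-2-en-1-yl]-2-iodohept-2-enoate; 21 5-bromo-2-methylpent-2-ene
Product: 23 methyl (2E,4R,6R)-4-hydroxy-6-[(1R,4S)-4-hydroxy-4-methylcyclohex-2-en-1-yl]-2-(4-methylpent-3-en-1-yl)hept-2-enoate, via alkylzinc bromide 22 (not isolated)
Conditions: 21, Zn, LiCl, THF, 50 °C; then 20, Pd(OAc)2 (cat.), SPhos (cat.), THF, 23 °C
Reagents that add atoms: none
Why: Negishi sp2–sp3 cross-coupling proceeds with retention at the alkenyl carbon, so the new chain should end cis to the carbinol and the ester trans to it, which is the (E)-enoate.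

**Step 14**
Reactants: 23 methyl (2E,4R,6R)-4-hydroxy-6-[(1R,4S)-4-hydroxy-4-methylcyclohex-2-en-1-yl]-2-(4-methylpent-3-en-1-yl)hept-2-enoate
Product: 24 methyl (2E,4R,6R)-4-(acetyloxy)-6-[(1R,4S)-4-hydroxy-4-methylcyclohex-2-en-1-yl]-2-(4-methylpent-3-en-1-yl)hept-2-enoate
Conditions: Ac2O, pyridine, DMAP (cat.), CH2Cl2, 0 °C
Reagents that add atoms: acetic anhydride, CC(=O)OC(C)=O
Why: DMAP-catalysed acetylation should be selective for the secondary allylic alcohol, because the tertiary ring alcohol is too hindered to react at 0 °C.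

**Compound list**
1 | but-3-yn-1-ol | OCCC#C | starting material
2 | 4-iodobut-3-yn-1-ol | OCCC#CI | intermediate
3 | (3Z)-4-iodobut-3-en-1-ol | OCC/C=C\I | intermediate
4 | (3Z)-4-iodobut-3-enal | O=CC/C=C\I | intermediate (not isolated)
5 | (3Z)-4-iodobut-3-enoic acid | OC(=O)C/C=C\I | intermediate
6 | (4S)-4-benzyl-1,3-oxazolidin-2-one | O=C1N[C@@H](Cc2ccccc2)CO1 | starting material
7 | 2,2-dimethylpropanoic (3Z)-4-iodobut-3-enoic anhydride | CC(C)(C)C(=O)OC(=O)C/C=C\I | intermediate (not isolated)
8 | (4S)-4-benzyl-3-[(3Z)-4-iodobut-3-enoyl]-1,3-oxazolidin-2-one | O=C1OC[C@H](Cc2ccccc2)N1C(=O)C/C=C\I | intermediate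
9 | but-3-en-2-one | CC(=O)C=C | starting material
10 | (4S)-4-benzyl-3-[(2S,3Z)-4-iodo-2-(3-oxobutyl)but-3-enoyl]-1,3-oxazolidin-2-one | CC(=O)CC[C@@H](/C=C\I)C(=O)N1[C@@H](Cc2ccccc2)COC1=O | intermediate (not isolated)
11 | (4S)-4-benzyl-3-[(1S,4S)-4-hydroxy-4-methylcyclohex-2-ene-1-carbonyl]-1,3-oxazolidin-2-one | O=C([C@@H]1C=C[C@@](C)(O)CC1)N1[C@@H](Cc2ccccc2)COC1=O | intermediate
12 | (1S,4S)-4-(hydroxymethyl)-1-methylcyclohex-2-en-1-ol | OC[C@@H]1C=C[C@@](C)(O)CC1 | intermediate
13 | (1S,4S)-4-hydroxy-4-methylcyclohex-2-ene-1-carbaldehyde | O=C[C@@H]1C=C[C@@](C)(O)CC1 | intermediate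
14 | S-ethyl (2E)-3-[(1S,4S)-4-hydroxy-4-methylcyclohex-2-en-1-yl]prop-2-enethioate | CCSC(=O)/C=C/[C@@H]1C=C[C@@](C)(O)CC1 | intermediate
15 | S-ethyl (3R)-3-[(1R,4S)-4-hydroxy-4-methylcyclohex-2-en-1-yl]butanethioate | CCSC(=O)C[C@@H](C)[C@@H]1C=C[C@@](C)(O)CC1 | intermediate
16 | (3R)-3-[(1R,4S)-4-hydroxy-4-methylcyclohex-2-en-1-yl]butanal | O=CC[C@@H](C)[C@@H]1C=C[C@@](C)(O)CC1 | intermediate
17 | methyl prop-2-ynoate | COC(=O)C#C | starting material
18 | methyl (4R,6R)-4-hydroxy-6-[(1R,4S)-4-hydroxy-4-methylcyclohex-2-en-1-yl]hept-2-ynoate | COC(=O)C#C[C@@H](C[C@@H](C)[C@@H]1C=C[C@@](C)(O)CC1)O | intermediate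
19 | sodium salt of the five-membered cyclic alkenyl(alkoxy)bis(2-methoxyethoxy)alanate formed from 18 (aluminium on the ester-bearing alkene carbon, cis to the carbinol oxygen; tertiary hydroxyl drawn free) | COC(=O)C1=C[C@@H](C[C@@H](C)[C@@H]2C=C[C@@](C)(O)CC2)O[Al-]1(OCCOC)OCCOC.[Na+] | intermediate (not isolated)
20 | methyl (2Z,4R,6R)-4-hydroxy-6-[(1R,4S)-4-hydroxy-4-methylcyclohex-2-en-1-yl]-2-iodohept-2-enoate | COC(=O)/C(I)=C/[C@@H](C[C@@H](C)[C@@H]1C=C[C@@](C)(O)CC1)O | intermediate
21 | 5-bromo-2-methylpent-2-ene | CC(C)=CCCBr | starting material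
22 | bromo(4-methylpent-3-en-1-yl)zinc | CC(C)=CCC[Zn]Br | intermediate (not isolated)
23 | methyl (2E,4R,6R)-4-hydroxy-6-[(1R,4S)-4-hydroxy-4-methylcyclohex-2-en-1-yl]-2-(4-methylpent-3-en-1-yl)hept-2-enoate | COC(=O)/C(=C/[C@@H](C[C@@H](C)[C@@H]1C=C[C@@](C)(O)CC1)O)CCC=C(C)C | intermediate
24 | methyl (2E,4R,6R)-4-(acetyloxy)-6-[(1R,4S)-4-hydroxy-4-methylcyclohex-2-en-1-yl]-2-(4-methylpent-3-en-1-yl)hept-2-enoate | COC(=O)/C(=C/[C@@H](C[C@@H](C)[C@@H]1C=C[C@@](C)(O)CC1)OC(C)=O)CCC=C(C)C | target

**Totals**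
Total step count: 14. Longest linear sequence: 14 steps (1 → 24).

**Steps most likely to fail**

Step 5 (proposed method). The second stage may stall if residual titanium alkoxides consume or tie up the divalent chromium. The ring CH of keto imide 10 may epimerise, or its double bond may move into conjugation, while it waits for ring closure. The ketone may also be attacked on the wrong face. The fallback uses known reactions only and builds the ring in a different bond order; it sets out from 9 and returns at 12. 3-[(tert-Butyldiphenylsilyl)oxy]propanal F1 is added to 9 under enamine catalysis (α,α-diphenylprolinol trimethylsilyl ether, the antipode that gives the 2R aldehyde) to give (2R)-2-{[(tert-butyldiphenylsilyl)oxy]methyl}-5-oxohexanal F2. Intramolecular aldol condensation (pyrrolidinium acetate, completing a Robinson annulation) gives (4S)-4-{[(tert-butyldiphenylsilyl)oxy]methyl}cyclohex-2-en-1-one F3. Corey–Chaykovsky epoxidation with dimethylsulfonium methylide, which attacks axially, gives (3S,6S)-6-{[(tert-butyldiphenylsilyl)oxy]methyl}-1-oxaspiro[2.5]oct-4-ene F4. LiEt3BH opens the epoxide at its CH2 group to give (1S,4S)-4-{[(tert-butyldiphenylsilyl)oxy]methyl}-1-methylcyclohex-2-en-1-ol F5, and Bu4NF then gives 12.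

Step 12. The α-alumino enoate may equilibrate through an aluminium allenolate and lose its geometry, the ester may be over-reduced, or protonolysis may outrun iodinolysis. The fallback builds the enoate by olefination instead; it sets out from 16 and returns at 23, bypassing 17 to 22. Wittig methoxymethylenation of 16 (Ph3P=CHOMe) gives (1S,4R)-4-[(2R)-5-methoxypent-4-en-2-yl]-1-methylcyclohex-2-en-1-ol F6 as an E/Z mixture, and Hg(OAc)2 in wet THF unmasks (4R)-4-[(1R,4S)-4-hydroxy-4-methylcyclohex-2-en-1-yl]pentanal F7. Separately, methyl (triphenyl-λ5-phosphanylidene)acetate is alkylated with 21 to (1-methoxy-6-methyl-1-oxohept-5-en-2-yl)triphenylphosphonium bromide F8, which NaOH converts into methyl 6-methyl-2-(triphenyl-λ5-phosphanylidene)hept-5-enoate F9. L-Proline-catalysed α-aminoxylation of F7 with nitrosobenzene gives (2R,4R)-2-(anilinooxy)-4-[(1R,4S)-4-hydroxy-4-methylcyclohex-2-en-1-yl]pentanal F10. This is olefinated in the same flask with F9 to methyl (2E,4R,6R)-4-(anilinooxy)-6-[(1R,4S)-4-hydroxy-4-methylcyclohex-2-en-1-yl]-2-(4-methylpent-3-en-1-yl)hept-2-enoate F11, and Zn/AcOH cleaves the N–O bond to give 23.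

Step 9. Methyl transfer may be slow or poorly face-selective because of the magnesium alkoxide of the free tertiary alcohol, the branched γ-carbon or a mismatched substrate–catalyst pairing. The fallback replaces catalyst control by auxiliary control; it sets out from 13 and returns at 16. Wittig reaction of 13 with (4R)-4-phenyl-3-[(triphenyl-λ5-phosphanylidene)acetyl]-1,3-oxazolidin-2-one gives (4R)-3-{(2E)-3-[(1S,4S)-4-hydroxy-4-methylcyclohex-2-en-1-yl]prop-2-enoyl}-4-phenyl-1,3-oxazolidin-2-one F12. MeMgBr with CuBr·SMe2 adds methyl to the chelated s-cis enoyl imide on the face away from the phenyl group to give (4R)-3-{(3R)-3-[(1R,4S)-4-hydroxy-4-methylcyclohex-2-en-1-yl]butanoyl}-4-phenyl-1,3-oxazolidin-2-one F13 (the other auxiliary antipode is used if the sense proves opposite). LiBH4 gives (3R)-3-[(1R,4S)-4-hydroxy-4-methylcyclohex-2-en-1-yl]butan-1-ol F14, and Dess–Martin oxidation returns 16.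

**Further compounds**
F1 | step 5 | 3-[(tert-butyldiphenylsilyl)oxy]propanal | O=CCCO[Si](c1ccccc1)(c1ccccc1)C(C)(C)C
F2 | step 5 | (2R)-2-{[(tert-butyldiphenylsilyl)oxy]methyl}-5-oxohexanal | CC(C)(C)[Si](c1ccccc1)(c1ccccc1)OC[C@@H](CCC(C)=O)C=O
F3 | step 5 | (4S)-4-{[(tert-butyldiphenylsilyl)oxy]methyl}cyclohex-2-en-1-one | CC(C)(C)[Si](c1ccccc1)(c1ccccc1)OC[C@@H]1C=CC(=O)CC1
F4 | step 5 | (3S,6S)-6-{[(tert-butyldiphenylsilyl)oxy]methyl}-1-oxaspiro[2.5]oct-4-ene | CC(C)(C)[Si](c1ccccc1)(c1ccccc1)OC[C@@H]1C=C[C@@]2(OC2)CC1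
F5 | step 5 | (1S,4S)-4-{[(tert-butyldiphenylsilyl)oxy]methyl}-1-methylcyclohex-2-en-1-ol | CC(C)(C)[Si](c1ccccc1)(c1ccccc1)OC[C@@H]1C=C[C@@](C)(O)CC1
F6 | step 12 | (1S,4R)-4-[(2R)-5-methoxypent-4-en-2-yl]-1-methylcyclohex-2-en-1-ol (E/Z mixture) | COC=CC[C@@H](C)[C@@H]1C=C[C@@](C)(O)CC1
F7 | step 12 | (4R)-4-[(1R,4S)-4-hydroxy-4-methylcyclohex-2-en-1-yl]pentanal | O=CCC[C@@H](C)[C@@H]1C=C[C@@](C)(O)CC1
F8 | step 12 | (1-methoxy-6-methyl-1-oxohept-5-en-2-yl)triphenylphosphonium bromide | COC(=O)C(CCC=C(C)C)[P+](c1ccccc1)(c1ccccc1)c1ccccc1.[Br-]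
F9 | step 12 | methyl 6-methyl-2-(triphenyl-λ5-phosphanylidene)hept-5-enoate | COC(=O)C(CCC=C(C)C)=P(c1ccccc1)(c1ccccc1)c1ccccc1
F10 | step 12 | (2R,4R)-2-(anilinooxy)-4-[(1R,4S)-4-hydroxy-4-methylcyclohex-2-en-1-yl]pentanal | O=C[C@@H](C[C@@H](C)[C@@H]1C=C[C@@](C)(O)CC1)ONc1ccccc1
F11 | step 12 | methyl (2E,4R,6R)-4-(anilinooxy)-6-[(1R,4S)-4-hydroxy-4-methylcyclohex-2-en-1-yl]-2-(4-methylpent-3-en-1-yl)hept-2-enoate | COC(=O)/C(=C/[C@@H](C[C@@H](C)[C@@H]1C=C[C@@](C)(O)CC1)ONc1ccccc1)CCC=C(C)C
F12 | step 9 | (4R)-3-{(2E)-3-[(1S,4S)-4-hydroxy-4-methylcyclohex-2-en-1-yl]prop-2-enoyl}-4-phenyl-1,3-oxazolidin-2-one | O=C1OC[C@@H](c2ccccc2)N1C(=O)/C=C/[C@@H]1C=C[C@@](C)(O)CC1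
F13 | step 9 | (4R)-3-{(3R)-3-[(1R,4S)-4-hydroxy-4-methylcyclohex-2-en-1-yl]butanoyl}-4-phenyl-1,3-oxazolidin-2-one | O=C1OC[C@@H](c2ccccc2)N1C(=O)C[C@@H](C)[C@@H]1C=C[C@@](C)(O)CC1
F14 | step 9 | (3R)-3-[(1R,4S)-4-hydroxy-4-methylcyclohex-2-en-1-yl]butan-1-ol | OCC[C@@H](C)[C@@H]1C=C[C@@](C)(O)CC1
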